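**Strategy**

Everything rests on a C7–H disconnection that breaks no skeletal bond: the target is traced back to a racemic α-aryloxy ketone, reached in two steps from propiophenone 1 (via bromide 2) and phenol 3. In this ketone 4, C8 (the methine carrying the methyl group and the ether oxygen to ring B, 4-allyl-2,6-dimethoxyphenyl) is bonded directly to the C7 carbonyl on ring A (3,4-dimethoxyphenyl), so its hydrogen is acidic and its configuration mobile. A ketoreductase-catalysed dynamic kinetic reduction should then form the C7–H bond and fix C7 (R) and C8 (S) together, giving target 5 directly.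

Key step: step 3

Remark: neolignan numbering is used (C7 = benzylic carbon, C8 = ether-bearing carbon, C9 = methyl). The target SMILES encodes (1R,2S) = (7R,8S), the anti (erythro) pair. The enzyme in step 3 is assumed to be a hit selected for this pair from a commercial NADPH-dependent ketoreductase panel.

**Route**

Step 1
Reactants: 1 3',4'-dimethoxypropiophenone
Product: 2 rac-2-bromo-1-(3,4-dimethoxyphenyl)propan-1-one
Conditions: CuBr2 (2.1 equiv), EtOAc/CHCl3 (1:1), reflux
Reagents that add atoms: copper(II) bromide, Br[Cu]Br
Why: α-Halogenation of an aryl alkyl ketone through its copper-bound enol should be selective for the enolisable CH2 and leave the carbonyl-deactivated dimethoxyarene alone; the new C–Br centre forms racemic, which is all the later steps need.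

Step 2
Reactants: 2 rac-2-bromo-1-(3,4-dimethoxyphenyl)propan-1-one; 3 4-allyl-2,6-dimethoxyphenol
Product: 4 rac-2-(4-allyl-2,6-dimethoxyphenoxy)-1-(3,4-dimethoxyphenyl)propan-1-one
Conditions: K2CO3 (2 equiv), acetone, reflux
Reagents that add atoms: none
Why: Williamson ether synthesis, in which the phenoxide displaces bromide at the carbonyl-activated α-carbon by SN2; carbonate is too weak to move the allyl double bond into conjugation, and C8 is formed racemic on purpose.

Step 3
Reactants: 4 rac-2-(4-allyl-2,6-dimethoxyphenoxy)-1-(3,4-dimethoxyphenyl)propan-1-one
Product: 5 (1R,2S)-2-(4-allyl-2,6-dimethoxyphenoxy)-1-(3,4-dimethoxyphenyl)propan-1-ol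
Conditions: KRED (screened, NADPH-dependent), NADP+ (cat.), i-PrOH (excess), 10% DMSO, 0.1 M borate pH 9.5–10, 35–40 °C
Reagents that add atoms: none
Why: The enzyme should bind the (S)-enantiomer of 4 and pass the C4 hydride of NADPH to the Si face of the C7 carbonyl (priorities O > C8 > aryl carbon), the carbonyl oxygen being protonated by the active-site acid, while isopropanol regenerates NADPH and ends as acetone. The closest known reaction type is the ketoreductase-mediated dynamic reductive kinetic resolution of configurationally labile α-substituted ketones. No ring is formed. C7 (R) is set by the carbonyl face that the enzyme pocket presents to the cofactor, and C8 (S) by the enzyme's choice of ketone enantiomer, the unreacted (R)-ketone returning to the racemate through the achiral enolate in the mildly basic buffer. The step needs enantiomer selection, facial selection and chemoselectivity: the first two hold as long as epimerisation outpaces reduction of the mismatched enantiomer, which the aryl ketone and the α-aryloxy group secure by acidifying C8–H, and the third holds because the terminal alkene and the methyl ethers are not substrates for a nicotinamide-dependent reductase. Once reduced, the product has no acidic C8–H, so neither centre can scramble afterwards.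

**Compound list**

1 | 3',4'-dimethoxypropiophenone (1-(3,4-dimethoxyphenyl)propan-1-one) | CCC(=O)c1ccc(OC)c(OC)c1 | starting material
2 | rac-2-bromo-1-(3,4-dimethoxyphenyl)propan-1-one | CC(Br)C(=O)c1ccc(OC)c(OC)c1 | intermediate
3 | 4-allyl-2,6-dimethoxyphenol (methoxyeugenol) | C=CCc1cc(OC)c(O)c(OC)c1 | starting material
4 | rac-2-(4-allyl-2,6-dimethoxyphenoxy)-1-(3,4-dimethoxyphenyl)propan-1-one | C=CCc1cc(OC)c(OC(C)C(=O)c2ccc(OC)c(OC)c2)c(OC)c1 | intermediate
5 | (1R,2S)-2-(4-allyl-2,6-dimethoxyphenoxy)-1-(3,4-dimethoxyphenyl)propan-1-ol | C=CCc1cc(OC)c(O[C@@H](C)[C@H](O)c2ccc(OC)c(OC)c2)c(OC)c1 | target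

Total step count: 3
Longest linear sequence: 3 steps (1 → 2 → 4 → 5)

**Steps most likely to fail**

Step 3. What may go wrong: epimerisation at C8 may be too slow relative to reduction of the mismatched (8R)-ketone, the available enzymes may deliver hydride to the wrong carbonyl face, or the reaction may stall because 4 dissolves poorly in buffer. Fallback, setting out from 3 and returning to the route at 5: the two centres would be installed one after the other by known chemistry. Mitsunobu etherification of 3 with commercial methyl (R)-lactate (PPh3, DIAD, THF, 0 °C to rt) should give, with inversion, methyl (S)-2-(4-allyl-2,6-dimethoxyphenoxy)propanoate F1. Treatment with MeNH(OMe)·HCl and i-PrMgCl (THF, −20 °C) should convert it into the Weinreb amide (S)-2-(4-allyl-2,6-dimethoxyphenoxy)-N-methoxy-N-methylpropanamide F2. Addition of 3,4-dimethoxyphenylmagnesium bromide (THF, −20 to 0 °C, cold acidic quench) should give the single-enantiomer ketone (S)-2-(4-allyl-2,6-dimethoxyphenoxy)-1-(3,4-dimethoxyphenyl)propan-1-one F3, which must be kept away from base. Chelation-controlled reduction with Zn(BH4)2 (Et2O, −30 °C) should then deliver hydride to the five-membered zinc chelate from the side opposite the C9 methyl and give the anti alcohol 5; the allyl group should not be hydroborated at this temperature.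

Step 2. What may go wrong: base-induced loss of HBr from 2 to the aryl vinyl ketone, or sluggish substitution because the phenoxide oxygen is flanked by two methoxy groups, with prolonged heating then inviting allyl-to-propenyl migration. Fallback, setting out from 2 and returning at 4: the ether bond would be made by alcohol activation under neutral conditions instead of halide displacement under base. Sodium formate in aqueous ethanol at reflux should displace the bromide of 2 to give rac-1-(3,4-dimethoxyphenyl)-1-oxopropan-2-yl formate F4 (not isolated), which should hydrolyse in the same pot to rac-2-hydroxy-1-(3,4-dimethoxyphenyl)propan-1-one F5. Mitsunobu coupling of this alcohol with phenol 3 (PPh3, DIAD, THF, 0 °C to rt) should then give ketone 4.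

Step 1. What may go wrong: over-bromination at the α-carbon or electrophilic bromination of the electron-rich ring A. Fallback, setting out from 1 and returning at 2: the enol would be preformed and then brominated with exactly one equivalent of a mild bromine source. TMSOTf and Et3N (CH2Cl2, 0 °C) should convert 1 into the silyl enol ether (Z)-[1-(3,4-dimethoxyphenyl)prop-1-enyloxy]trimethylsilane F6, and NBS (THF, 0 °C) should brominate its nucleophilic carbon to give 2 without free bromine or acid being present.

**Further compounds**

F1 | step 3 | methyl (S)-2-(4-allyl-2,6-dimethoxyphenoxy)propanoate | C=CCc1cc(OC)c(O[C@@H](C)C(=O)OC)c(OC)c1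
F2 | step 3 | (S)-2-(4-allyl-2,6-dimethoxyphenoxy)-N-methoxy-N-methylpropanamide | C=CCc1cc(OC)c(O[C@@H](C)C(=O)N(C)OC)c(OC)c1
F3 | step 3 | (S)-2-(4-allyl-2,6-dimethoxyphenoxy)-1-(3,4-dimethoxyphenyl)propan-1-one | C=CCc1cc(OC)c(O[C@@H](C)C(=O)c2ccc(OC)c(OC)c2)c(OC)c1
F4 | step 2 | rac-1-(3,4-dimethoxyphenyl)-1-oxopropan-2-yl formate | CC(OC=O)C(=O)c1ccc(OC)c(OC)c1
F5 | step 2 | rac-2-hydroxy-1-(3,4-dimethoxyphenyl)propan-1-one | CC(O)C(=O)c1ccc(OC)c(OC)c1
F6 | step 1 | (Z)-[1-(3,4-dimethoxyphenyl)prop-1-enyloxy]trimethylsilane | C/C=C(\O[Si](C)(C)C)c1ccc(OC)c(OC)c1
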